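**Retrosynthetic overview** (eudesmane numbering: C1–C10 ring carbons, C11–C13 acrylate unit)
1. The C4 methyl/hydroxyl and the C3 angelate are added last to bicyclic enone 14: methyl addition to C4=O, and carboxylate SN2 on a 3α-bromide.
2. Ring B of 14 is opened at C6–C7: the precursor is monocyclic keto acetal 12, with C6 as a dimethyl acetal on C5 and C7 as the γ-carbon of a 2-(methoxycarbonyl)allylsilane at the end of the C10–C9–C8 chain.
3. Enabling feature: C5 is the α-carbon of the ring A ketone C4 and carries C6 at the aldehyde oxidation level. C6 is first the electrophile for C7 (ring B = C5–C6–C7–C8–C9–C10) and then loses methanol toward C5 to give C5=C6; the silicon on C13 turns the nucleophile into the C11=C13 acrylate.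
4. 12 comes from 3-methylcyclohex-2-enone: asymmetric conjugate addition of a butenyl Grignard sets C10, the resulting enolate places C6 on C5, and ozonolysis/Horner–Wadsworth–Emmons builds the allylsilane.
5. Ring order: ring A is bought with the starting enone; ring B is closed in step 6, where the C5 epimers and alkene isomers of 12 converge on one product.

Key step: step 6

Remark: the ligand enantiomer in step 1 is assumed to be the one that gives the (R)-configured quaternary carbon of 4; all later stereocentres are then set by substrate control.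

**Step 1**
Reactants: 1 3-methylcyclohex-2-en-1-one; 2 but-3-en-1-ylmagnesium bromide
Product: 4 (R)-{[3-(but-3-en-1-yl)-3-methylcyclohex-1-en-1-yl]oxy}trimethylsilane, via bromomagnesium enolate 3 (not isolated)
Conditions: Cu(OTf)2 (3 mol %), chiral imidazolinium salt as N-heterocyclic carbene precursor (4 mol %), Et2O, −30 °C; then Me3SiCl, Et3N, HMPA, −30 °C → rt
Reagents that add atoms: chlorotrimethylsilane, C[Si](C)(C)Cl
Why: Copper-catalysed asymmetric conjugate addition of a Grignard reagent to a β,β-disubstituted cyclohexenone should set the quaternary carbon C10 under ligand control, and O-silylation of the regiodefined magnesium enolate locks the enol double bond between C4 and C5.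

**Step 2**
Reactants: 4 (R)-{[3-(but-3-en-1-yl)-3-methylcyclohex-1-en-1-yl]oxy}trimethylsilane; 5 trimethyl orthoformate
Product: 6 (3R)-3-(but-3-en-1-yl)-2-(dimethoxymethyl)-3-methylcyclohexan-1-one (both C2 epimers)
Conditions: Me3SiOTf (10 mol %), CH2Cl2, −78 °C
Reagents that add atoms: none
Why: Mukaiyama-type alkylation of the silyl enol ether by the dimethoxycarbenium ion from the orthoester should attach C6 regiospecifically to C5 at the aldehyde oxidation level, and the new C5 stereocentre is of no consequence because step 6 erases it.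

**Step 3**
Reactants: 6 (3R)-3-(but-3-en-1-yl)-2-(dimethoxymethyl)-3-methylcyclohexan-1-one
Product: 8 3-[(1R)-2-(dimethoxymethyl)-1-methyl-3-oxocyclohexyl]propanal, via ozonide 7 (not isolated)
Conditions: O3, CH2Cl2, −78 °C; then PPh3, −78 °C → rt
Reagents that add atoms: ozone, [O-][O+]=O
Why: Ozonolysis with reductive work-up should cleave the only alkene and leave the ketone and the acetal untouched, which shortens the chain to the C7 aldehyde.

**Step 4**
Reactants: 9 trimethyl phosphonoacetate; 10 (iodomethyl)trimethylsilane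
Product: 11 methyl 2-(dimethoxyphosphoryl)-3-(trimethylsilyl)propanoate (racemic)
Conditions: NaH, DME, 0 °C; then 10, 70 °C
Reagents that add atoms: none
Why: SN2 alkylation of the sodium phosphonoacetate carbanion with the primary α-silyl iodide should give the phosphonate that carries the C11–C13 unit with silicon on C13.

**Step 5**
Reactants: 8 3-[(1R)-2-(dimethoxymethyl)-1-methyl-3-oxocyclohexyl]propanal; 11 methyl 2-(dimethoxyphosphoryl)-3-(trimethylsilyl)propanoate
Product: 12 methyl (2Z)-5-[(1R)-2-(dimethoxymethyl)-1-methyl-3-oxocyclohexyl]-2-[(trimethylsilyl)methyl]pent-2-enoate (main alkene isomer; the E isomer is carried along)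
Conditions: NaH, THF, 0 °C; then 8, 0 °C → rt
Reagents that add atoms: none
Why: Horner–Wadsworth–Emmons olefination should take place only at the aldehyde and build the C7=C11 bond of the 2-(methoxycarbonyl)allylsilane, whose alkene geometry is irrelevant because step 6 destroys it.

**Step 6**
Reactants: 12 methyl (2Z)-5-[(1R)-2-(dimethoxymethyl)-1-methyl-3-oxocyclohexyl]-2-[(trimethylsilyl)methyl]pent-2-enoate
Product: 14 methyl 2-[(2R,4aR)-4a-methyl-8-oxo-2,3,4,4a,5,6,7,8-octahydronaphthalen-2-yl]prop-2-enoate, via beta-methoxy ketone 13 (not isolated)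
Conditions: Me3SiOTf (0.3 equiv), CH2Cl2, −78 → −20 °C; then DBU (2 equiv), −20 °C → rt
Reagents that add atoms: none
Why: Me3SiOTf ionises the dimethyl acetal to the C6 oxocarbenium ion, which is attacked by C7, the γ-carbon of the 2-(methoxycarbonyl)allylsilane, in an anti-SE2' sense; loss of the silyl group from C13 then creates the C11=C13 exo-methylene ester and returns Me3SiOTf, and DBU finally expels methanol across C5–C6 by an E1cB elimination driven by the C4 carbonyl. The closest known reaction type is the intramolecular Hosomi–Sakurai cyclisation of 2-(alkoxycarbonyl)allylsilanes onto aldehydes and acetals, which gives carbocycles bearing an α-methylene ester, combined with the standard β-elimination of a β-alkoxy ketone. Ring B closes in the 6-exo-trig mode with respect to both the C6=O+ and the C7=C11 π bonds. The only stereocentre that survives, C7, is controlled by the C10 quaternary centre: in the chair-like transition state the C10 methyl is axial on the forming ring and the bulky C7=C11 unit takes the equatorial position, which places the side chain cis to that methyl (7R). The step needs chemoselective activation of the acetal beside the ketone and the ester, which the much easier ionisation of an acetal by a silyl triflate should secure, and it needs one position for each new double bond, which the silicon on C13 and the acidity of C5–H (α to the C4 carbonyl and β to the methoxy group) should secure. Both C5 epimers (which can interconvert through the enol ether under the acidic conditions) and both alkene isomers of 12 should converge on 14, since C5, C6 and the C7=C11 geometry are all erased.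

**Step 7**
Reactants: 14 methyl 2-[(2R,4aR)-4a-methyl-8-oxo-2,3,4,4a,5,6,7,8-octahydronaphthalen-2-yl]prop-2-enoate
Product: 17 methyl 2-[(2R,4aS,7R)-7-bromo-4a-methyl-8-oxo-2,3,4,4a,5,6,7,8-octahydronaphthalen-2-yl]prop-2-enoate, via lithium dienolate 15 (not isolated), via trimethylsilyl dienol ether 16 (not isolated)
Conditions: LiN(SiMe3)2, THF, −78 °C; Me3SiCl, −78 °C; then N-bromosuccinimide, −78 °C
Reagents that add atoms: N-bromosuccinimide, O=C1CCC(=O)N1Br (for the intermediates only: LiN(SiMe3)2, [Li]N([Si](C)(C)C)[Si](C)(C)C; chlorotrimethylsilane, C[Si](C)(C)Cl)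
Why: Kinetic α'-deprotonation at C3, O-silylation and electrophilic bromination of the 2-silyloxydiene should deliver bromine axially to C3 from the face opposite to the axial C10 methyl of the conformationally fixed ring A, giving the 3α-bromide.

**Step 8**
Reactants: 17 methyl 2-[(2R,4aS,7R)-7-bromo-4a-methyl-8-oxo-2,3,4,4a,5,6,7,8-octahydronaphthalen-2-yl]prop-2-enoate; 18 angelic acid [(2Z)-2-methylbut-2-enoic acid]
Product: 19 methyl 2-[(2R,4aS,7S)-4a-methyl-7-{[(2Z)-2-methylbut-2-enoyl]oxy}-8-oxo-2,3,4,4a,5,6,7,8-octahydronaphthalen-2-yl]prop-2-enoate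
Conditions: 18 (1.5 equiv), Cs2CO3 (0.75 equiv), DMF, rt; then 17, 0 °C → rt
Reagents that add atoms: none
Why: SN2 displacement of the axial α-keto bromide by cesium angelate should proceed with inversion to the equatorial 3β-ester, and alkylation of a carboxylate does not expose the (Z)-alkene of the angelate to the isomerisation that acyl activation can cause.

**Step 9**
Reactants: 19 methyl 2-[(2R,4aS,7S)-4a-methyl-7-{[(2Z)-2-methylbut-2-enoyl]oxy}-8-oxo-2,3,4,4a,5,6,7,8-octahydronaphthalen-2-yl]prop-2-enoate
Product: 20 methyl 2-[(2R,4aS,7S,8R)-8-hydroxy-4a,8-dimethyl-7-{[(2Z)-2-methylbut-2-enoyl]oxy}-2,3,4,4a,5,6,7,8-octahydronaphthalen-2-yl]prop-2-enoate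
Conditions: MeMgBr, CeCl3, THF, −78 °C; then pH 7 buffer
Reagents that add atoms: methylmagnesium bromide, C[Mg]Br
Why: 1,2-Addition of the organocerium reagent formed from MeMgBr and CeCl3 should be selective for the ketone over the three esters at −78 °C, and equatorial attack from the α-face, away from the syn-axial C10 methyl, sets C4 with the hydroxyl axial and cis to the 3β-angelate.

**Compound list**
1 | 3-methylcyclohex-2-en-1-one | CC1=CC(=O)CCC1 | starting material
2 | but-3-en-1-ylmagnesium bromide | C=CCC[Mg]Br | starting material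
3 | bromomagnesium (R)-3-(but-3-en-1-yl)-3-methylcyclohex-1-en-1-olate | Br[Mg]OC1=C[C@](C)(CCC1)CCC=C | intermediate
4 | (R)-{[3-(but-3-en-1-yl)-3-methylcyclohex-1-en-1-yl]oxy}trimethylsilane | C[Si](C)(C)OC1=C[C@](C)(CCC1)CCC=C | intermediate
5 | trimethyl orthoformate | COC(OC)OC | starting material
6 | (3R)-3-(but-3-en-1-yl)-2-(dimethoxymethyl)-3-methylcyclohexan-1-one (C2 epimers) | COC(OC)C1[C@](C)(CCCC1=O)CCC=C | intermediate
7 | (3R)-2-(dimethoxymethyl)-3-methyl-3-[2-(1,2,4-trioxolan-3-yl)ethyl]cyclohexan-1-one (ozonide) | COC(OC)C1[C@](C)(CCCC1=O)CCC2OCOO2 | intermediate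
8 | 3-[(1R)-2-(dimethoxymethyl)-1-methyl-3-oxocyclohexyl]propanal (C2 epimers of the ring) | COC(OC)C1[C@](C)(CCCC1=O)CCC=O | intermediate
9 | trimethyl phosphonoacetate | COC(=O)CP(=O)(OC)OC | starting material
10 | (iodomethyl)trimethylsilane | C[Si](C)(C)CI | starting material
11 | methyl 2-(dimethoxyphosphoryl)-3-(trimethylsilyl)propanoate (racemic) | COC(=O)C(C[Si](C)(C)C)P(=O)(OC)OC | intermediate
12 | methyl (2Z)-5-[(1R)-2-(dimethoxymethyl)-1-methyl-3-oxocyclohexyl]-2-[(trimethylsilyl)methyl]pent-2-enoate (ring C2 epimers; E isomer also present) | COC(OC)C1[C@](C)(CCCC1=O)CC/C=C(\C[Si](C)(C)C)C(=O)OC | intermediate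
13 | methyl 2-[(2S,4aR)-1-methoxy-4a-methyl-8-oxodecahydronaphthalen-2-yl]prop-2-enoate (epimers at C1 and C8a) | C=C(C(=O)OC)[C@H]1C(OC)C2[C@](C)(CCCC2=O)CC1 | intermediate
14 | methyl 2-[(2R,4aR)-4a-methyl-8-oxo-2,3,4,4a,5,6,7,8-octahydronaphthalen-2-yl]prop-2-enoate | C=C(C(=O)OC)[C@H]1C=C2[C@](C)(CCCC2=O)CC1 | intermediate
15 | methyl 2-[(2R,4aS)-8-(lithiooxy)-4a-methyl-2,3,4,4a,5,6-hexahydronaphthalen-2-yl]prop-2-enoate (lithium dienolate) | C=C(C(=O)OC)[C@H]1C=C2[C@](C)(CCC=C2O[Li])CC1 | intermediate
16 | methyl 2-[(2R,4aS)-4a-methyl-8-[(trimethylsilyl)oxy]-2,3,4,4a,5,6-hexahydronaphthalen-2-yl]prop-2-enoate | C=C(C(=O)OC)[C@H]1C=C2[C@](C)(CCC=C2O[Si](C)(C)C)CC1 | intermediate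
17 | methyl 2-[(2R,4aS,7R)-7-bromo-4a-methyl-8-oxo-2,3,4,4a,5,6,7,8-octahydronaphthalen-2-yl]prop-2-enoate | C=C(C(=O)OC)[C@H]1C=C2[C@](C)(CC[C@@H](Br)C2=O)CC1 | intermediate
18 | angelic acid, (2Z)-2-methylbut-2-enoic acid | C/C=C(/C)C(=O)O | starting material
19 | methyl 2-[(2R,4aS,7S)-4a-methyl-7-{[(2Z)-2-methylbut-2-enoyl]oxy}-8-oxo-2,3,4,4a,5,6,7,8-octahydronaphthalen-2-yl]prop-2-enoate | C=C(C(=O)OC)[C@H]1C=C2[C@](C)(CC[C@H](OC(=O)/C(C)=C\C)C2=O)CC1 | intermediate
20 | methyl 2-[(2R,4aS,7S,8R)-8-hydroxy-4a,8-dimethyl-7-{[(2Z)-2-methylbut-2-enoyl]oxy}-2,3,4,4a,5,6,7,8-octahydronaphthalen-2-yl]prop-2-enoate | C=C(C(=O)OC)[C@H]1C=C2[C@](C)(CC[C@H](OC(=O)/C(C)=C\C)[C@]2(C)O)CC1 | target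

**Totals**
Total step count: 9. Longest linear sequence: 8 steps (steps 1, 2, 3, 5, 6, 7, 8, 9).

**Steps most likely to fail**

1. Step 6. The ester-deactivated allylsilane may attack the oxocarbenium ion too slowly, so that protodesilylation or acid-induced migration of the new double bonds competes, and facial selectivity at C7 may be eroded. The fallback sets out from 8 and comes back at 14, and replaces the allylsilane by an electron-rich alkene whose side chain is oxidised afterwards. Wittig olefination of 8 with isopropylidenetriphenylphosphorane (isopropyltriphenylphosphonium iodide, n-BuLi, THF, −78 °C) should give (3R)-2-(dimethoxymethyl)-3-methyl-3-(4-methylpent-3-en-1-yl)cyclohexan-1-one F1. Me3SiOTf in CH2Cl2 at −78 °C followed by DBU should then close the same C6–C7 bond by a Prins-type cation–olefin cyclisation, with proton loss from a methyl group and elimination of methanol, to give (4aR,7R)-4a-methyl-7-(prop-1-en-2-yl)-3,4,4a,5,6,7-hexahydronaphthalen-1(2H)-one F2. Allylic oxidation of the isopropenyl methyl group (SeO2 cat., t-BuOOH, CH2Cl2) should give (4aR,7R)-7-(3-hydroxyprop-1-en-2-yl)-4a-methyl-3,4,4a,5,6,7-hexahydronaphthalen-1(2H)-one F3. Dess–Martin periodinane should give 2-[(2R,4aR)-4a-methyl-8-oxo-2,3,4,4a,5,6,7,8-octahydronaphthalen-2-yl]prop-2-enal F4, and NaClO2/NaH2PO4/2-methylbut-2-ene should give 2-[(2R,4aR)-4a-methyl-8-oxo-2,3,4,4a,5,6,7,8-octahydronaphthalen-2-yl]prop-2-enoic acid F5. Methylation with Me3SiCHN2 (MeOH/toluene) returns 14.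

2. Step 8. Dehydrobromination to the cross-conjugated dienone, or epimerisation of the bromide before substitution, may compete and give the wrong C3 configuration. The fallback sets out from 14 and comes back at 19, and introduces oxygen first and the ester second. The silyl dienol ether 16, generated as in step 7, is oxidised with dimethyldioxirane (acetone/CH2Cl2, −78 °C; then citric acid, MeOH) in a Rubottom oxidation. This should deliver oxygen to the same α-face and give methyl 2-[(2R,4aS,7R)-7-hydroxy-4a-methyl-8-oxo-2,3,4,4a,5,6,7,8-octahydronaphthalen-2-yl]prop-2-enoate F6. Mitsunobu esterification with 18 (PPh3, DIAD, toluene, 0 °C) should invert C3 and give 19.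

3. Step 9. The organometallic reagent may attack the ester groups, or the neighbouring alkoxide may migrate or cleave the angelate. The fallback sets out from 17 and comes back at 20, and adds the methyl group before the angelate is present. Displacement of the bromide with HCO2Cs (DMF, rt) should give methyl 2-[(2R,4aS,7S)-7-(formyloxy)-4a-methyl-8-oxo-2,3,4,4a,5,6,7,8-octahydronaphthalen-2-yl]prop-2-enoate F7. Excess MeMgBr/CeCl3 (THF, −78 → 0 °C) should add to C4 and remove the formyl group to give methyl 2-[(2R,4aS,7S,8R)-7,8-dihydroxy-4a,8-dimethyl-2,3,4,4a,5,6,7,8-octahydronaphthalen-2-yl]prop-2-enoate F8. Yamaguchi esterification with 18 (2,4,6-trichlorobenzoyl chloride, Et3N; then DMAP, toluene) should acylate only the secondary hydroxyl and give 20.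

**Further compounds**
F1 | step 6 | (3R)-2-(dimethoxymethyl)-3-methyl-3-(4-methylpent-3-en-1-yl)cyclohexan-1-one | COC(OC)C1[C@](C)(CCCC1=O)CCC=C(C)C
F2 | step 6 | (4aR,7R)-4a-methyl-7-(prop-1-en-2-yl)-3,4,4a,5,6,7-hexahydronaphthalen-1(2H)-one | C=C(C)[C@H]1C=C2[C@](C)(CCCC2=O)CC1
F3 | step 6 | (4aR,7R)-7-(3-hydroxyprop-1-en-2-yl)-4a-methyl-3,4,4a,5,6,7-hexahydronaphthalen-1(2H)-one | OCC(=C)[C@H]1C=C2[C@](C)(CCCC2=O)CC1
F4 | step 6 | 2-[(2R,4aR)-4a-methyl-8-oxo-2,3,4,4a,5,6,7,8-octahydronaphthalen-2-yl]prop-2-enal | O=CC(=C)[C@H]1C=C2[C@](C)(CCCC2=O)CC1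
F5 | step 6 | 2-[(2R,4aR)-4a-methyl-8-oxo-2,3,4,4a,5,6,7,8-octahydronaphthalen-2-yl]prop-2-enoic acid | OC(=O)C(=C)[C@H]1C=C2[C@](C)(CCCC2=O)CC1
F6 | step 8 | methyl 2-[(2R,4aS,7R)-7-hydroxy-4a-methyl-8-oxo-2,3,4,4a,5,6,7,8-octahydronaphthalen-2-yl]prop-2-enoate | C=C(C(=O)OC)[C@H]1C=C2[C@](C)(CC[C@@H](O)C2=O)CC1
F7 | step 9 | methyl 2-[(2R,4aS,7S)-7-(formyloxy)-4a-methyl-8-oxo-2,3,4,4a,5,6,7,8-octahydronaphthalen-2-yl]prop-2-enoate | C=C(C(=O)OC)[C@H]1C=C2[C@](C)(CC[C@H](OC=O)C2=O)CC1
F8 | step 9 | methyl 2-[(2R,4aS,7S,8R)-7,8-dihydroxy-4a,8-dimethyl-2,3,4,4a,5,6,7,8-octahydronaphthalen-2-yl]prop-2-enoate | C=C(C(=O)OC)[C@H]1C=C2[C@](C)(CC[C@H](O)[C@]2(C)O)CC1
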